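(All runs are simulated for an exercise.)

**Turnover count.** If each catalyst turns over at a pace proportional to c(reagent), one constant carries the early flask. Its product with c(reagent) and the time is the turnover count, or turnover number: target made per catalyst charged. Count times loading gives target in percent.

| flask | substrate | reagent | free catalyst | temperature | remark | time |
|---|---|---|---|---|---|---|
| east | 0.050 M | 0.90 equiv | 7.5 mol% | 50 °C | run made earlier |  |
| north-east | 0.10 M | 0.90 equiv | 5 mol% | 50 °C | run made earlier |  |
| alpha | 0.050 M | 0.900 equiv | 5 mol% | 50 °C |  | 30 min |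
| zeta | 0.050 M | 3.60 equiv | 5 mol% | 50 °C |  | 30 min |
| beta | 0.050 M | 0.900 equiv | 5 mol% | 90 °C |  | 30 min |
| delta | 0.050 M | 3.60 equiv | 5 mol% | 90 °C |  | 30 min |

| run | time / min | target / % | substrate / % |
|---|---|---|---|
| east | 2.50 | 3 | 92 |
| east | 5.00 | 3 | 94 |
| east | 8.00 | 6 | 88 |
| east | 10.0 | 4 | 88 |
| east | 12.0 | 7 | 86 |
| east | 15.0 | 11 | 87 |
| east | 20.0 | 18 | 85 |
| north-east | 1.33 | 1 | 97 |
| north-east | 2.00 | 2 | 95 |
| north-east | 3.00 | 5 | 93 |
| north-east | 5.00 | 11 | 91 |
| north-east | 8.00 | 10 | 89 |
| north-east | 12.0 | 17 | 81 |
| north-east | 20.0 | 22 | 75 |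

(readings scatter by 2 percentage points)

- the earlier runs were read with a standard deviation of 2 percentage points
- steps under discussion: substrate + free catalyst <-> catalyst intermediate A; reagent + free catalyst -> spent catalyst; catalyst intermediate B -> free catalyst + target; reagent + catalyst intermediate A <-> catalyst intermediate B
- the earlier runs do not show what temperature does; that part of a forecast is a guess

- all flasks from highest to lowest amount of target, in percent of the substrate charged, at 30 min (alpha / zeta / beta / delta)
- the amount of target, in percent of the substrate charged of the flask you put first, at 30 min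
- the amount of target, in percent of the substrate charged of the flask you put last, at 30 min

**The constant.** We read it from the last target readings. East gives 2.67 L mol⁻¹ min⁻¹ and north-east gives 2.44 L mol⁻¹ min⁻¹. Each carries the scatter of 2 percentage points, yet they lie close although the charges differ. We keep their mean, 2.56 L mol⁻¹ min⁻¹, as the turnover constant.

**First rung.** In east, substrate reads 92 % at 2.50 min, with 7.5 mol% of catalyst charged. We read this as binding. That reading comes sooner than one turnover in alpha, which takes 8.70 min.

**Middle rungs.** Zeta turns over in 2.17 min, faster than alpha. At this pace alpha would need 157 min to drain its reagent, the limiting reagent, and that is longer than the run. Zeta would need 43.5 min to drain its substrate, not far above the run.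

**Both ends.** Alpha's count is 3.45, so we commit to 17.2 % of target, against a ceiling of 0.900 in reagent equivalents. Zeta's count is 13.8, or 69.0 %, but this assumes an unbent line. Temperature stays a guess.

**The forecast.** It gives delta > beta > zeta > alpha, with 72 % first and 15 % last, a little below our alpha. Of the loss of catalyst it says: “Deactivation is barely resolved in these noisy runs”.

**The result.** The order is beta > delta > zeta > alpha, with 57.3 % first and 14.3 % last.

    substrate + free catalyst ⇌ catalyst intermediate A (K = 18.0 L mol⁻¹, k = 64.0 L mol⁻¹ min⁻¹, Ea = 59.0 kJ mol⁻¹, ΔH = 3.00 kJ mol⁻¹)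
    reagent + free catalyst → spent catalyst (k = 0.500 L mol⁻¹ min⁻¹, Ea = 53.0 kJ mol⁻¹)
    catalyst intermediate B → free catalyst + target (k = 1.40 min⁻¹, Ea = 83.0 kJ mol⁻¹)
    reagent + catalyst intermediate A ⇌ catalyst intermediate B (K = 5.70 L mol⁻¹, k = 57.0 L mol⁻¹ min⁻¹, Ea = 49.0 kJ mol⁻¹, ΔH = −16.0 kJ mol⁻¹)
    (constants at 50 °C)

**Counts compared.** Delta's target reads 53.4 % at 15.0 min and 53.4 % at 30.0 min, with spent catalyst at 99.9 % of its charge at the earlier time. Alpha made 2.87 turnovers against our 3.45. Zeta made 5.63 against our 13.8, with spent catalyst at 71.7 %. At 90 °C, delta made 10.7 on 3.60 equiv of reagent and beta made 11.5 on 0.900 equiv. The neighbour of beta charged with 0.540 equiv of reagent made 8.67 turnovers, for 43.4 % of target.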